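**Plan**
1. Cuts: (a) the C13–C14 sp3–sp2 bond, giving a bicyclic vinyl core and an irone-derived dienyl iodide; (b) the ether bond O–C7 together with the ring bond C6–C11, unfolding the 6-oxabicyclo[3.2.1]octane to an acyclic 2-vinyl-2,3-epoxy alcohol; (c) epoxide to Z tetrasubstituted allylic alcohol; (d) the C9–C10 sp3–sp2 bond, giving a dienyl silyl ether and an iododienol.
2. Enabling feature: the ether CH2 (C26) hangs axially from quaternary C11, 1,3 to the tertiary ether carbon C7 of the cyclohexane, and C11 is vicinal to the tertiary carbinol C10. C10–C11 is thus the retron of an epoxide, C7 that of a cyclohexyl cation, and the CH2OH of the epoxy alcohol is the internal trap.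
3. Forward: both olefin geometries are built first (aldol condensation on a β-methyl butyrolactone; anti-carbomagnesiation of but-2-yn-1-ol), joined by B-alkyl Suzuki coupling and epoxidised. One cascade then closes the carbocycle and the oxolane; a second B-alkyl Suzuki coupling adds the side chain, and the end groups are adjusted.
4. Stereochemistry: C2 from hydrogenation with Ru(OAc)2[(R)-BINAP]; C10 and C11 from Sharpless epoxidation; C6 and C7 from olefin geometry through a chair; the irone ring from the chiral pool; the E,E-diene from syn-carboalumination and stereoretentive coupling.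
5. Locants used in the text only: C1 = CHO carbon, C2 = its α-carbon, C3–C5 = hydroxypropyl chain (C3 = CH2OH), C6 = ring CH, C7 = ether bridgehead, C8 and C9 = ring CH2, C10 = carbinol carbon, C11 = quaternary bridgehead, C26 = OCH2, C12–C17 = chain from C11 to the irone ring.

Key step: step 12

Assumption 1: (+)-cis-α-irone of (2S,6R) configuration [(1R,5S) in the ring numbering used below], the main irone of Iris pallida oil, is taken as purchasable in enantiopure form; racemic α-irone would need a resolution first.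
Assumption 2: in step 1 the (R)-antipode of BINAP is taken to deliver the (S)-lactone; if the sense is the opposite, (S)-BINAP is used.
Abbreviations: TBS = tert-butyldimethylsilyl, TBDPS = tert-butyldiphenylsilyl, 9-BBN = 9-borabicyclo[3.3.1]nonane, LDA = LiN(iPr)2, KHMDS = KN(SiMe3)2, DIBAL-H = (iBu)2AlH.

**Step 1**
Reactants: 1 4-methylfuran-2(5H)-one
Product: 2 (4S)-4-methyloxolan-2-one
Conditions: Ru(OAc)2[(R)-BINAP] (1 mol %), H2 (100 atm), CH2Cl2/MeOH, 50 °C
Reagents that add atoms: none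
Why: Asymmetric hydrogenation of a β-substituted butenolide by Ru(OAc)2[(R)-BINAP], in which the ligand antipode fixes the methyl-bearing centre (later C2, the α-carbon of the aldehyde).

**Step 2**
Reactants: 3 butane-1,4-diol
Product: 4 4-(TBDPSO)butan-1-ol
Conditions: NaH (1.0 equiv), THF, 0 °C; then TBDPSCl (1.0 equiv), rt
Reagents that add atoms: tert-butyl(chloro)diphenylsilane, CC(C)(C)[Si](Cl)(c1ccccc1)c1ccccc1
Why: Monosilylation of a symmetrical diol through its monosodium alkoxide; TBDPS is chosen as a bulky, weakly nucleophilic ether that survives to the last step.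

**Step 3**
Reactants: 4 4-(TBDPSO)butan-1-ol
Product: 5 4-(TBDPSO)butanal
Conditions: TEMPO (10 mol %), PhI(OAc)2 (1.1 equiv), CH2Cl2, rt
Reagents that add atoms: none
Why: TEMPO/PhI(OAc)2 oxidation of a primary alcohol stops at the aldehyde and leaves the silyl ether untouched.

**Step 4**
Reactants: 2 (4S)-4-methyloxolan-2-one; 5 4-(TBDPSO)butanal
Product: 6 (4S)-3-[1-hydroxy-4-(TBDPSO)butyl]-4-methyloxolan-2-one (epimers at C3 and at the carbinol carbon)
Conditions: LDA (1.1 equiv), THF, −78 °C; then 5; aq NH4Cl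
Reagents that add atoms: none
Why: Lithium enolate aldol addition of the lactone to the aldehyde; the two new centres are erased in step 5, so their configuration is immaterial.

**Step 5**
Reactants: 6 (4S)-3-[1-hydroxy-4-(TBDPSO)butyl]-4-methyloxolan-2-one
Product: 8 (3E,4S)-3-[4-(TBDPSO)butylidene]-4-methyloxolan-2-one, via mesylate 7 (not isolated)
Conditions: MsCl, Et3N, CH2Cl2, 0 °C; then DBU, rt
Reagents that add atoms: none
Why: Mesylation and E1cB elimination (aldol condensation) should give the thermodynamically preferred E α-alkylidene lactone, which places the butylidene chain cis to C2, the geometry that later becomes the C6 configuration.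

**Step 6**
Reactants: 8 (3E,4S)-3-[4-(TBDPSO)butylidene]-4-methyloxolan-2-one
Product: 9 (3E,4S)-3-[4-(TBDPSO)butylidene]-4-methyloxolan-2-ol (lactol, both anomers)
Conditions: DIBAL-H (1.1 equiv), CH2Cl2, −78 °C; aq potassium sodium tartrate
Reagents that add atoms: none
Why: 1,2-Reduction of a lactone by DIBAL-H at low temperature stops at the lactol.

**Step 7**
Reactants: 9 (3E,4S)-3-[4-(TBDPSO)butylidene]-4-methyloxolan-2-ol
Product: 10 (2S,3Z)-3-ethenyl-2-methyl-7-(TBDPSO)hept-3-en-1-ol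
Conditions: Ph3PCH3Br (3 equiv), KHMDS (3 equiv), THF, 0 °C; then 9, −78 °C → rt
Reagents that add atoms: methyltriphenylphosphonium bromide, C[P+](c1ccccc1)(c1ccccc1)c1ccccc1.[Br-]
Why: Wittig methylenation of the open hydroxy enal form of the lactol turns the former lactone carbon into the C8=C9 vinyl group and frees the C1 hydroxyl without touching the trisubstituted olefin.

**Step 8**
Reactants: 10 (2S,3Z)-3-ethenyl-2-methyl-7-(TBDPSO)hept-3-en-1-ol
Product: 11 (2S,3Z)-3-ethenyl-2-methyl-1-(TBSO)-7-(TBDPSO)hept-3-ene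
Conditions: TBSCl, imidazole, DMF, rt
Reagents that add atoms: tert-butyl(chloro)dimethylsilane, CC(C)(C)[Si](C)(C)Cl
Why: Standard silylation of a primary alcohol; TBS can later be removed in the presence of TBDPS.

**Step 9**
Reactants: 12 but-2-yn-1-ol
Product: 14 (2Z)-2-ethenyl-3-iodobut-2-en-1-ol, via cyclic alkenylmagnesium alkoxide 13 (not isolated)
Conditions: CH2=CHMgCl (3.5 equiv), THF/cyclohexane, 70 °C; then I2, THF, −78 → 0 °C
Reagents that add atoms: vinylmagnesium chloride, C=C[Mg]Cl; iodine, II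
Why: Hydroxyl-directed anti-carbomagnesiation of a propargylic alcohol puts vinyl on the proximal alkyne carbon and magnesium in a five-membered chelate cis to CH2OH, so iodinolysis with retention gives the Z iodide.

**Step 10**
Reactants: 11 (2S,3Z)-3-ethenyl-2-methyl-1-(TBSO)-7-(TBDPSO)hept-3-ene; 14 (2Z)-2-ethenyl-3-iodobut-2-en-1-ol
Product: 16 (2Z,6Z)-2-ethenyl-3-methyl-6-[(2S)-1-(TBSO)propan-2-yl]-10-(TBDPSO)deca-2,6-dien-1-ol, via B-alkyl-9-BBN 15 (not isolated)
Conditions: 9-BBN (1.05 equiv), THF, 0 °C → rt; then 14, Pd(dppf)Cl2 (5 mol %), AsPh3 (5 mol %), Cs2CO3, DMF/H2O, rt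
Reagents that add atoms: none
Why: 9-BBN hydroborates only the terminal vinyl group of the 1,3-diene (boron on C9), and the B-alkyl Suzuki–Miyaura coupling proceeds with retention at the iodoalkene, placing the C9 chain cis to CH2OH.

**Step 11**
Reactants: 16 (2Z,6Z)-2-ethenyl-3-methyl-6-[(2S)-1-(TBSO)propan-2-yl]-10-(TBDPSO)deca-2,6-dien-1-ol
Product: 17 [(2R,3S)-2-ethenyl-3-methyl-3-{(3Z)-3-[(2S)-1-(TBSO)propan-2-yl]-7-(TBDPSO)hept-3-en-1-yl}oxiran-2-yl]methanol
Conditions: Ti(OiPr)4 (10 mol %), D-(−)-diisopropyl tartrate (12 mol %), t-BuOOH (2 equiv), 4 Å MS, CH2Cl2, −25 °C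
Reagents that add atoms: tert-butyl hydroperoxide, CC(C)(C)OO
Why: Katsuki–Sharpless asymmetric epoxidation acts only on the allylic olefin, and D-(−)-tartrate delivers oxygen in the sense by which nerol gives its (2R,3S)-epoxide, setting C10 and C11 together.

**Step 12**
Reactants: 17 [(2R,3S)-2-ethenyl-3-methyl-3-{(3Z)-3-[(2S)-1-(TBSO)propan-2-yl]-7-(TBDPSO)hept-3-en-1-yl}oxiran-2-yl]methanol
Product: 19 (1S,2S,5R,8S)-1-ethenyl-2-methyl-5-[(2R)-1-(TBSO)propan-2-yl]-8-[3-(TBDPSO)propyl]-6-oxabicyclo[3.2.1]octan-2-ol, via tertiary cyclohexyl cation 18 (not isolated)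
Conditions: Ph4PBF4 (10 mol %), (CF3)2CHOH/CH2Cl2 (1:4), −40 → 0 °C
Reagents that add atoms: none
Why: Proposed new method: hydrogen-bond activation of the tertiary allylic C11–O bond of the vinyl epoxide (the vinyl group stabilises positive charge at C11 and overrides the inductive bias of the neighbouring CH2OH) lets the C6=C7 olefin attack C11 anti to the leaving oxygen through a six-membered chair, and the tertiary cation formed at C7 is captured by the axial C26 hydroxyl; the closest known reaction type is the epoxide-initiated cation–olefin cyclisation with heteroatom termination, which has not been shown on a fully substituted 2-vinyl-2,3-epoxy alcohol whose own hydroxyl ends the cascade. The carbocycle closes 6-endo with respect to both the oxirane (both oxirane carbons end up in the ring) and the olefin, and the oxolane closes by 5-exo capture of the cation, so the 6-oxabicyclo[3.2.1]octane arises in one operation. C10 keeps the configuration set in step 11 and C11 is inverted, so the (2R,3S)-epoxide of the Z olefin puts OH equatorial and CH2OH axial; C6 follows from the Z geometry of the trisubstituted olefin in the chair (the propyl chain, trans to C8, becomes equatorial), and C7 can only be bonded by oxygen on the face that carries the axial CH2OH. The step needs opening at C11 and not C10 (secured by allylic stabilisation and because only C11 is within reach of the olefin through a six-membered ring), chair and not boat folding (only one methyl group is axial), and capture by the C26 hydroxyl in preference to proton loss or to the C10 oxygen and the bulky silyl ether oxygens (secured by its 1,3-diaxial position over the empty orbital). The vinyl group is the activating group of the precursor and is carried on as the coupling handle of step 15.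

**Step 13**
Reactants: 20 (+)-cis-α-irone, (3E)-4-[(1R,5S)-2,5,6,6-tetramethylcyclohex-2-en-1-yl]but-3-en-2-one
Product: 22 (3E)-4-[(1R,5S)-2,5,6,6-tetramethylcyclohex-2-en-1-yl]but-3-en-1-yne, via dienyl diethyl phosphate 21 (not isolated)
Conditions: LDA (1.05 equiv), THF, −78 °C; ClP(O)(OEt)2; then LDA (2.3 equiv), −78 → 0 °C
Reagents that add atoms: none
Why: One-pot conversion of a methyl ketone into a terminal alkyne through the kinetic enol phosphate and its elimination (Negishi alkyne synthesis), which carries over the E olefin and both ring stereocentres.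

**Step 14**
Reactants: 22 (3E)-4-[(1R,5S)-2,5,6,6-tetramethylcyclohex-2-en-1-yl]but-3-en-1-yne
Product: 24 (1E,3E)-1-iodo-2-methyl-4-[(1R,5S)-2,5,6,6-tetramethylcyclohex-2-en-1-yl]buta-1,3-diene, via alkenyldimethylalane 23 (not isolated)
Conditions: AlMe3 (2 equiv), Cp2ZrCl2 (25 mol %), CH2Cl2, 0 °C → rt; then I2, THF, −30 °C
Reagents that add atoms: trimethylaluminium, C[Al](C)C; iodine, II
Why: Cp2ZrCl2-catalysed syn-carboalumination of the terminal alkyne (Negishi carboalumination) puts methyl on the internal carbon and aluminium on the terminus, and iodinolysis with retention gives the E iodide.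

**Step 15**
Reactants: 19 (1S,2S,5R,8S)-1-ethenyl-2-methyl-5-[(2R)-1-(TBSO)propan-2-yl]-8-[3-(TBDPSO)propyl]-6-oxabicyclo[3.2.1]octan-2-ol; 24 (1E,3E)-1-iodo-2-methyl-4-[(1R,5S)-2,5,6,6-tetramethylcyclohex-2-en-1-yl]buta-1,3-diene
Product: 26 (1S,2S,5R,8S)-2-methyl-1-{(3E,5E)-4-methyl-6-[(1R,5S)-2,5,6,6-tetramethylcyclohex-2-en-1-yl]hexa-3,5-dien-1-yl}-5-[(2R)-1-(TBSO)propan-2-yl]-8-[3-(TBDPSO)propyl]-6-oxabicyclo[3.2.1]octan-2-ol, via B-alkyl-9-BBN 25 (not isolated)
Conditions: 9-BBN (2.0 equiv), THF, rt → 40 °C; H2O; then 24, Pd(dppf)Cl2 (10 mol %), AsPh3, Cs2CO3, DMF, rt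
Reagents that add atoms: none
Why: Hydroboration of the monosubstituted vinyl group (boron on the terminal carbon C13) and B-alkyl Suzuki–Miyaura coupling with retention of the iodide geometry complete the E,E-diene side chain.

**Step 16**
Reactants: 26 (the bis-silyl ether from step 15)
Product: 27 (2R)-2-[(1S,2S,5R,8S)-2-hydroxy-2-methyl-1-{(3E,5E)-4-methyl-6-[(1R,5S)-2,5,6,6-tetramethylcyclohex-2-en-1-yl]hexa-3,5-dien-1-yl}-8-[3-(TBDPSO)propyl]-6-oxabicyclo[3.2.1]octan-5-yl]propan-1-ol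
Conditions: PPTS (20 mol %), MeOH, rt
Reagents that add atoms: none
Why: Acid-catalysed methanolysis should cleave the primary TBS ether much faster than the primary TBDPS ether.

**Step 17**
Reactants: 27 (the primary alcohol from step 16)
Product: 28 (2S)-2-[(1S,2S,5R,8S)-2-hydroxy-2-methyl-1-{(3E,5E)-4-methyl-6-[(1R,5S)-2,5,6,6-tetramethylcyclohex-2-en-1-yl]hexa-3,5-dien-1-yl}-8-[3-(TBDPSO)propyl]-6-oxabicyclo[3.2.1]octan-5-yl]propanal
Conditions: Dess–Martin periodinane, NaHCO3, CH2Cl2, 0 °C → rt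
Reagents that add atoms: none
Why: Buffered Dess–Martin oxidation converts the primary alcohol into the aldehyde, while the tertiary alcohol cannot be oxidised and the α-stereocentre is not exposed to base.

**Step 18**
Reactants: 28 (the TBDPS-protected aldehyde from step 17)
Product: 29 (2S)-2-[(1S,2S,5R,8S)-2-hydroxy-8-(3-hydroxypropyl)-2-methyl-1-{(3E,5E)-4-methyl-6-[(1R,5S)-2,5,6,6-tetramethylcyclohex-2-en-1-yl]hexa-3,5-dien-1-yl}-6-oxabicyclo[3.2.1]octan-5-yl]propanal (CNP0419303.1)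
Conditions: HF·pyridine, pyridine/THF, 0 °C → rt
Reagents that add atoms: none
Why: Buffered fluoride desilylation frees the last hydroxyl under conditions chosen to avoid retro-oxa-Michael opening or epimerisation of the β-alkoxy aldehyde.

**Compound list**
1 | 4-methylfuran-2(5H)-one | CC1=CC(=O)OC1 | starting material
2 | (4S)-4-methyloxolan-2-one | O=C1OC[C@@H](C)C1 | intermediate
3 | butane-1,4-diol | OCCCCO | starting material
4 | 4-(TBDPSO)butan-1-ol | OCCCCO[Si](c1ccccc1)(c2ccccc2)C(C)(C)C | intermediate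
5 | 4-(TBDPSO)butanal | O=CCCCO[Si](c1ccccc1)(c2ccccc2)C(C)(C)C | intermediate
6 | (4S)-3-[1-hydroxy-4-(TBDPSO)butyl]-4-methyloxolan-2-one (epimer mixture at C3 and carbinol carbon) | O=C1OC[C@@H](C)C1C(O)CCCO[Si](c2ccccc2)(c3ccccc3)C(C)(C)C | intermediate
7 | methanesulfonate of 6 | O=C1OC[C@@H](C)C1C(OS(C)(=O)=O)CCCO[Si](c2ccccc2)(c3ccccc3)C(C)(C)C | intermediate
8 | (3E,4S)-3-[4-(TBDPSO)butylidene]-4-methyloxolan-2-one | O=C1OC[C@@H](C)/C1=C\CCCO[Si](c2ccccc2)(c3ccccc3)C(C)(C)C | intermediate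
9 | (3E,4S)-3-[4-(TBDPSO)butylidene]-4-methyloxolan-2-ol (both anomers) | OC1OC[C@@H](C)/C1=C\CCCO[Si](c2ccccc2)(c3ccccc3)C(C)(C)C | intermediate
10 | (2S,3Z)-3-ethenyl-2-methyl-7-(TBDPSO)hept-3-en-1-ol | C=C/C(=C/CCCO[Si](c1ccccc1)(c2ccccc2)C(C)(C)C)[C@H](C)CO | intermediate
11 | (2S,3Z)-3-ethenyl-2-methyl-1-(TBSO)-7-(TBDPSO)hept-3-ene | C=C/C(=C/CCCO[Si](c1ccccc1)(c2ccccc2)C(C)(C)C)[C@H](C)CO[Si](C)(C)C(C)(C)C | intermediate
12 | but-2-yn-1-ol | CC#CCO | starting material
13 | cyclic alkenylmagnesium alkoxide (4-ethenyl-3-methyl-2,5-dihydro-1,2-oxamagnesole) | CC1=C(C=C)CO[Mg]1 | intermediate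
14 | (2Z)-2-ethenyl-3-iodobut-2-en-1-ol | OC/C(C=C)=C(/C)I | intermediate
15 | 9-{(3Z)-3-[(2S)-1-(TBSO)propan-2-yl]-7-(TBDPSO)hept-3-en-1-yl}-9-BBN | C1CCC2CCCC1B2CC/C(=C/CCCO[Si](c3ccccc3)(c4ccccc4)C(C)(C)C)[C@H](C)CO[Si](C)(C)C(C)(C)C | intermediate
16 | (2Z,6Z)-2-ethenyl-3-methyl-6-[(2S)-1-(TBSO)propan-2-yl]-10-(TBDPSO)deca-2,6-dien-1-ol | OC/C(C=C)=C(/C)CC/C(=C/CCCO[Si](c1ccccc1)(c2ccccc2)C(C)(C)C)[C@H](C)CO[Si](C)(C)C(C)(C)C | intermediate
17 | [(2R,3S)-2-ethenyl-3-methyl-3-{(3Z)-3-[(2S)-1-(TBSO)propan-2-yl]-7-(TBDPSO)hept-3-en-1-yl}oxiran-2-yl]methanol | OC[C@@]1(C=C)O[C@@]1(C)CC/C(=C/CCCO[Si](c2ccccc2)(c3ccccc3)C(C)(C)C)[C@H](C)CO[Si](C)(C)C(C)(C)C | intermediate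
18 | tertiary cyclohexyl cation after C6–C11 closure (cation at C7, free CH2OH on C11) | C=C[C@@]1(CO)[C@H](CCCO[Si](c2ccccc2)(c3ccccc3)C(C)(C)C)[C+]([C@H](C)CO[Si](C)(C)C(C)(C)C)CC[C@]1(C)O | intermediate
19 | (1S,2S,5R,8S)-1-ethenyl-2-methyl-5-[(2R)-1-(TBSO)propan-2-yl]-8-[3-(TBDPSO)propyl]-6-oxabicyclo[3.2.1]octan-2-ol | C=C[C@]12CO[C@]([C@H](C)CO[Si](C)(C)C(C)(C)C)(CC[C@]1(C)O)[C@H]2CCCO[Si](c3ccccc3)(c4ccccc4)C(C)(C)C | intermediate
20 | (+)-cis-α-irone, (3E)-4-[(1R,5S)-2,5,6,6-tetramethylcyclohex-2-en-1-yl]but-3-en-2-one | CC1=CC[C@H](C)C(C)(C)[C@@H]1/C=C/C(C)=O | starting material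
21 | diethyl (3E)-4-[(1R,5S)-2,5,6,6-tetramethylcyclohex-2-en-1-yl]buta-1,3-dien-2-yl phosphate | CC1=CC[C@H](C)C(C)(C)[C@@H]1/C=C/C(=C)OP(=O)(OCC)OCC | intermediate
22 | (3E)-4-[(1R,5S)-2,5,6,6-tetramethylcyclohex-2-en-1-yl]but-3-en-1-yne | CC1=CC[C@H](C)C(C)(C)[C@@H]1/C=C/C#C | intermediate
23 | dimethyl{(1E,3E)-2-methyl-4-[(1R,5S)-2,5,6,6-tetramethylcyclohex-2-en-1-yl]buta-1,3-dien-1-yl}alane | CC1=CC[C@H](C)C(C)(C)[C@@H]1/C=C/C(C)=C/[Al](C)C | intermediate
24 | (1E,3E)-1-iodo-2-methyl-4-[(1R,5S)-2,5,6,6-tetramethylcyclohex-2-en-1-yl]buta-1,3-diene | CC1=CC[C@H](C)C(C)(C)[C@@H]1/C=C/C(C)=C/I | intermediate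
25 | B-alkyl-9-BBN from 19 (boron on the terminal carbon of the former vinyl group) | C1CCC2CCCC1B2CC[C@]34CO[C@]([C@H](C)CO[Si](C)(C)C(C)(C)C)(CC[C@]3(C)O)[C@H]4CCCO[Si](c5ccccc5)(c6ccccc6)C(C)(C)C | intermediate
26 | (1S,2S,5R,8S)-2-methyl-1-{(3E,5E)-4-methyl-6-[(1R,5S)-2,5,6,6-tetramethylcyclohex-2-en-1-yl]hexa-3,5-dien-1-yl}-5-[(2R)-1-(TBSO)propan-2-yl]-8-[3-(TBDPSO)propyl]-6-oxabicyclo[3.2.1]octan-2-ol | CC1=CC[C@H](C)C(C)(C)[C@@H]1/C=C/C(C)=C/CC[C@]12CO[C@]([C@H](C)CO[Si](C)(C)C(C)(C)C)(CC[C@]1(C)O)[C@H]2CCCO[Si](c3ccccc3)(c4ccccc4)C(C)(C)C | intermediate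
27 | (2R)-2-[(1S,2S,5R,8S)-2-hydroxy-2-methyl-1-{(3E,5E)-4-methyl-6-[(1R,5S)-2,5,6,6-tetramethylcyclohex-2-en-1-yl]hexa-3,5-dien-1-yl}-8-[3-(TBDPSO)propyl]-6-oxabicyclo[3.2.1]octan-5-yl]propan-1-ol | CC1=CC[C@H](C)C(C)(C)[C@@H]1/C=C/C(C)=C/CC[C@]12CO[C@]([C@H](C)CO)(CC[C@]1(C)O)[C@H]2CCCO[Si](c3ccccc3)(c4ccccc4)C(C)(C)C | intermediate
28 | (2S)-2-[(1S,2S,5R,8S)-2-hydroxy-2-methyl-1-{(3E,5E)-4-methyl-6-[(1R,5S)-2,5,6,6-tetramethylcyclohex-2-en-1-yl]hexa-3,5-dien-1-yl}-8-[3-(TBDPSO)propyl]-6-oxabicyclo[3.2.1]octan-5-yl]propanal | CC1=CC[C@H](C)C(C)(C)[C@@H]1/C=C/C(C)=C/CC[C@]12CO[C@]([C@H](C)C=O)(CC[C@]1(C)O)[C@H]2CCCO[Si](c3ccccc3)(c4ccccc4)C(C)(C)C | intermediate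
29 | (2S)-2-[(1S,2S,5R,8S)-2-hydroxy-8-(3-hydroxypropyl)-2-methyl-1-{(3E,5E)-4-methyl-6-[(1R,5S)-2,5,6,6-tetramethylcyclohex-2-en-1-yl]hexa-3,5-dien-1-yl}-6-oxabicyclo[3.2.1]octan-5-yl]propanal | CC1=CC[C@H](C)C(C)(C)[C@@H]1/C=C/C(C)=C/CC[C@]12CO[C@]([C@H](C)C=O)(CC[C@]1(C)O)[C@H]2CCCO | target

**Totals**
Total step count: 18. Longest linear sequence: 14 steps (steps 2, 3, 4, 5, 6, 7, 8, 10, 11, 12, 15, 16, 17, 18, from butane-1,4-diol).

**Steps most likely to fail**

1. Step 12, the step that bears the label for a proposed new method. What may go wrong: ionisation of the tertiary allylic C–O bond ahead of C–C bond formation, with loss of configurational fidelity at C11 or a 1,2-alkyl shift to a ketone; or proton loss from the C7 cation outrunning capture by the hydroxyl. The fallback sets out from 17 and comes back to the route at 19, separating the two ring closures and using known reaction types. Treatment of 17 with Et2AlCl (CH2Cl2, −78 °C), a classical Lewis-acid epoxide–olefin monocyclisation ended by proton loss from C8, should give the cyclohexene diol (1S,2S,3R)-2-ethenyl-2-(hydroxymethyl)-1-methyl-4-[(2S)-1-(TBSO)propan-2-yl]-3-[3-(TBDPSO)propyl]cyclohex-4-en-1-ol F1. Iodoetherification of F1 (I2, NaHCO3, MeCN, 0 °C), the textbook closure of a cyclohex-3-enylmethanol to a 6-oxabicyclo[3.2.1]octane, should then give the iodo ether (1S,2S,4S,5R,8S)-1-ethenyl-4-iodo-2-methyl-5-[(2R)-1-(TBSO)propan-2-yl]-8-[3-(TBDPSO)propyl]-6-oxabicyclo[3.2.1]octan-2-ol F2, in which iodine stands on the ring CH next to the ether bridgehead and trans to the oxygen bridge. Radical deiodination of F2 (Bu3SnH, AIBN, toluene, 80 °C) leads to 19.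

2. Step 11. What may go wrong: weak facial discrimination by the Ti(OiPr)4/diisopropyl tartrate catalyst on a tetrasubstituted olefin that carries a vinyl group on the carbinol-bearing carbon, and titanium-promoted opening of the tertiary allylic epoxide during reaction or work-up. The fallback sets out from 16 and comes back to the route at 19. Hydroxyl-directed epoxidation without a chiral reagent (VO(acac)2, t-BuOOH, toluene, 0 °C) should give 17 together with its epoxide diastereomer [(2S,3R)-2-ethenyl-3-methyl-3-{(3Z)-3-[(2S)-1-(TBSO)propan-2-yl]-7-(TBDPSO)hept-3-en-1-yl}oxiran-2-yl]methanol F3; the two are diastereomers because C2 is already fixed. The mixture of 17 and F3 is taken through step 12, which should give 19 and its ring diastereomer (1R,2R,5S,8R)-1-ethenyl-2-methyl-5-[(2R)-1-(TBSO)propan-2-yl]-8-[3-(TBDPSO)propyl]-6-oxabicyclo[3.2.1]octan-2-ol F4. Compound 19 and F4 now differ at centres next to C2 and are separated by chromatography, and 19 continues.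

3. Step 13. What may go wrong: deprotonation of the doubly allylic ring CH by excess LDA, leading to epimerisation or olefin migration into conjugation. The fallback sets out from 20 and comes back to the route at 24, skipping steps 13 and 14. Horner–Wadsworth–Emmons olefination (triethyl phosphonoacetate, NaH, THF, 0 °C → rt; the minor 2Z isomer is removed by chromatography) should give ethyl (2E,4E)-3-methyl-5-[(1R,5S)-2,5,6,6-tetramethylcyclohex-2-en-1-yl]penta-2,4-dienoate F5. Saponification of F5 (LiOH, THF/MeOH/H2O) gives (2E,4E)-3-methyl-5-[(1R,5S)-2,5,6,6-tetramethylcyclohex-2-en-1-yl]penta-2,4-dienoic acid F6. Catalytic Hunsdiecker iododecarboxylation of F6 (N-iodosuccinimide, LiOAc cat., MeCN/H2O) with retention of olefin geometry then gives 24.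

**Further compounds**
F1 | step 12 | (1S,2S,3R)-2-ethenyl-2-(hydroxymethyl)-1-methyl-4-[(2S)-1-(TBSO)propan-2-yl]-3-[3-(TBDPSO)propyl]cyclohex-4-en-1-ol | C=C[C@@]1(CO)[C@H](CCCO[Si](c2ccccc2)(c3ccccc3)C(C)(C)C)C([C@H](C)CO[Si](C)(C)C(C)(C)C)=CC[C@]1(C)O
F2 | step 12 | (1S,2S,4S,5R,8S)-1-ethenyl-4-iodo-2-methyl-5-[(2R)-1-(TBSO)propan-2-yl]-8-[3-(TBDPSO)propyl]-6-oxabicyclo[3.2.1]octan-2-ol | C=C[C@]12CO[C@]([C@H](C)CO[Si](C)(C)C(C)(C)C)([C@@H](I)C[C@]1(C)O)[C@H]2CCCO[Si](c3ccccc3)(c4ccccc4)C(C)(C)C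
F3 | step 11 | [(2S,3R)-2-ethenyl-3-methyl-3-{(3Z)-3-[(2S)-1-(TBSO)propan-2-yl]-7-(TBDPSO)hept-3-en-1-yl}oxiran-2-yl]methanol | OC[C@]1(C=C)O[C@]1(C)CC/C(=C/CCCO[Si](c2ccccc2)(c3ccccc3)C(C)(C)C)[C@H](C)CO[Si](C)(C)C(C)(C)C
F4 | step 11 | (1R,2R,5S,8R)-1-ethenyl-2-methyl-5-[(2R)-1-(TBSO)propan-2-yl]-8-[3-(TBDPSO)propyl]-6-oxabicyclo[3.2.1]octan-2-ol | C=C[C@@]12CO[C@@]([C@H](C)CO[Si](C)(C)C(C)(C)C)(CC[C@@]1(C)O)[C@@H]2CCCO[Si](c3ccccc3)(c4ccccc4)C(C)(C)C
F5 | step 13 | ethyl (2E,4E)-3-methyl-5-[(1R,5S)-2,5,6,6-tetramethylcyclohex-2-en-1-yl]penta-2,4-dienoate | CC1=CC[C@H](C)C(C)(C)[C@@H]1/C=C/C(C)=C/C(=O)OCC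
F6 | step 13 | (2E,4E)-3-methyl-5-[(1R,5S)-2,5,6,6-tetramethylcyclohex-2-en-1-yl]penta-2,4-dienoic acid | CC1=CC[C@H](C)C(C)(C)[C@@H]1/C=C/C(C)=C/C(=O)O
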